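## The problem

Compound 21, methyl 7-hydroxy-5-[2-(4-hydroxyphenyl)ethyl]-2,2-dimethyl-8-(3-methylbut-2-enyl)-2H-chromene-6-carboxylate, is an achiral prenylated bibenzyl built on a benzene ring (ring A) with six different substituents. In benzoate numbering these are the ester at C1, a hydroxyl at C2, a prenyl group at C3, the pyran oxygen at C4, the pyran carbon at C5 and the 2-(4-hydroxyphenyl)ethyl chain at C6. Ring B, the 2,2-dimethyl-2H-pyran, is ortho-fused across C4–C5, and ring C, the para-hydroxyphenyl group, hangs from C6 on a saturated two-carbon chain. There is no stereocentre, so no centre has to control another; the difficulty is purely positional. Two five-carbon isoprenoid units flank the C4 oxygen, the one at C3 left open and the one at C5 closed to the pyran, so the synthesis must tell C3 from C5 and the C2 hydroxyl from the C4 oxygen. The 2H-chromene, the ortho-prenylphenol (which closes to a chroman in acid) and the electron-rich free phenols rule out strong acid, electrophilic halogen and unselective oxidants late in the route. The methyl ester, hydrogen-bonded to the C2 hydroxyl, is robust. The enabling feature is the meta relationship of the C2 and C4 oxygens with the ester on C1 next to the chain-bearing C6. C1 and C6 with their substituents are an alk-2-ynoate, and C2–C5 are a 1,1,3-trioxygenated butadiene whose terminal carbon (C5) can carry the future pyran carbons.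

## Retrosynthesis

**21 from 20.** The last cut is the O–Si bond on ring C. The ring C phenol stays silylated until the end because a free phenol there would compete in the phenoxide alkylation and in the quinone oxidation. A silyl ether is chosen over an acetal because fluoride removes it without acid, which the chromene and the ortho-prenylphenol would not tolerate. The forward step only has to leave ester, chromene and prenyl group alone.

**20 from 18 and 2.** The C3–CH2 bond of the open prenyl group is cut next, giving chromene 18 and prenyl bromide 2. Carrying both prenyl groups before pyran closure would reopen the C3/C5 question, since an oxidative closure could use either chain. Once ring B exists, C3 is the only ring carbon bearing hydrogen and it lies between the phenoxide oxygen and the pyran oxygen. The forward reaction must favour carbon over oxygen alkylation.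

**18 from 16.** The O–CMe2 bond and the unsaturation of ring B are removed together, leading to resorcylate 16 with a prenyl group on C5 and free hydroxyls at C2 and C4. The C5 chain has one oxygen neighbour only (C4), so closure cannot go astray. Annulating a C5-unsubstituted resorcylate with a five-carbon enal would instead favour C3, the carbon between the oxygens. The forward step is a dehydrogenative cyclisation that must spare the bibenzyl CH2 groups.

**16 from 7 and 14 (key disconnection).** Ring A is cut at C1–C2 and C5–C6 into diene 7 (C2–C5 with both oxygens and the prenyl group) and ynoate 14 (C1, C6, the ester and the chain to ring C). Electrophilic substitution of a preformed resorcylate could not place a chain at C5 selectively against C3. The cycloaddition fixes every position through the two components, and the product is already aromatic after loss of methanol. A hexasubstituted arene is thereby reduced to two acyclic pieces. The forward reaction must deliver one orientation and tolerate the hindered diene terminus.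

**7 from 5, 4, 1 and 2.** The diene is the double enol silyl ether of β-keto ester 4, reached through the mono-silyl enol ether 5. Keto ester 4 is cut at the C4–C5 bond into methyl acetoacetate 1 and prenyl bromide 2 (γ-alkylation of the dianion). The second silylation must give the Z C3=C4 bond so that the prenyl group sits outside the s-cis diene.

**14 from 12, 11, 9 and 8.** The ynoate is cut at the alkyne–ester bond and then at the alkyne itself (one-carbon homologation of aldehyde 11 through dibromoalkene 12). Aldehyde 11 comes from ester 9 by partial reduction, and 9 from commercial methyl 3-(4-hydroxyphenyl)propanoate 8 by silylation. Each step is a standard operation on a simple chain.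

## Roads not taken

**Alternative 1:** Ring A is cut at C1–C6 and C2–C3. A malonate diester adds to enone A1 at the carbon that becomes C6, and the ketone enolate on the prenyl-bearing methylene then attacks a malonate ester, closing the ring as dione A2.
- Merits: three cheap components; the ester, the C3 prenyl group and the C6 chain arrive in one operation. With C3 occupied, a later pyran annulation at the C4 hydroxyl can only use C5. It would be several steps shorter than the chosen route and needs no sensitive bis-silyl diene.
- Weak points: A2 is at the cyclohexane-1,3-dione oxidation level and must be dehydrogenated in the presence of a prenyl alkene ortho to two emerging phenols. The usual halogen oxidants add to or cyclise onto that alkene, and a quinone oxidant could close the C3 chain onto either oxygen, building the wrong pyran. Ring B then has to be annulated by C–C bond formation at C5 on a pentasubstituted ring, next to the C6 chain. The acetal on ring C would finally be removed with acid in the presence of the chromene and the ortho-prenylphenol.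
- Comparison: the chosen plan is longer, but it reaches the aromatic level directly, brings the C5 carbons in with the ring, and adds the last prenyl group at the most nucleophilic carbon.

**Alternative 2:** Ring A is cut at C1–C2, C3–C4 and C4–C5. Cyclobutenone A3 opens thermally to a vinylketene, which adds to siloxyalkyne A4; a second ring opening and a 6π closure give A5, with the prenyl group at C3, a free phenol at C4 and a silyl ether at C2.
- Merits: the regiochemistry is dictated by the components, and the two oxygens are differentiated in the ring-forming step. This is better than the chosen plan, which relies on the hydrogen bond of the C2 hydroxyl to the ester.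
- Weak points: A5 has neither the C1 ester nor the C5 carbons, so two C–C bonds remain to be made on a crowded ring. The carboxyl group would have to be introduced at C1 between an oxygen and the C6 chain, in several steps and in the presence of prenyl and chromene units. A3 and A4 each need a multistep preparation of their own.
- Comparison: the chosen plan brings the ester and the C5 carbons in the cycloaddition and leaves one C–C bond (C3 prenyl) for later.

**Alternative 3:** Only ring B is cut, at the bond from its C4 to its C3 and at O–CMe2. Salicylaldehyde A6, an alkenylboronic acid and a secondary amine condense; the alkenyl group moves from boron to the iminium carbon, the amine is eliminated on heating, and oxa-6π closure gives chromene A7.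
- Merits: the pyran position is fixed by the formyl carbon, and the conditions are mild and non-oxidative. In this respect it is gentler than the quinone oxidation of the chosen plan.
- Weak points: this is an endgame only. A6 is a hexasubstituted benzene that must first be made, with a formyl group placed at C5 next to the C6 chain on a ring already carrying prenyl, ester and phenol groups; electrophilic formylation there is hindered and its reagents threaten the ortho-prenylphenol. The acetal of A7 would again be removed with acid at the end.
- Comparison: in the chosen plan the C5 carbons are set by the same step that builds ring A, so no formylation is needed.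

Key step: step 8

Assumption: 5 and the ketene acetal end of 7 may form as mixtures of double-bond isomers. The isomers drawn are the expected major ones; only the C3=C4 geometry of 7 matters and all of it is erased in step 8.

## Route

Step 1
Reactants: 1 methyl acetoacetate; 2 1-bromo-3-methylbut-2-ene (prenyl bromide)
Product: 4 methyl 7-methyl-3-oxooct-6-enoate, via sodium lithium dianion of methyl acetoacetate 3 (not isolated)
Conditions: NaH, THF, 0 °C; n-BuLi, 0 °C; then 2, 0 °C to rt; aq. HCl
Reagents that add atoms: none
Why: Dianion alkylation of a β-keto ester (Weiler): the second deprotonation creates the more basic γ-carbanion, which alone attacks the primary allylic bromide, while the α-position stays protected as the enolate until the quench.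

Step 2
Reactants: 4 methyl 7-methyl-3-oxooct-6-enoate
Product: 5 methyl (2E)-7-methyl-3-(trimethylsilyloxy)octa-2,6-dienoate
Conditions: Me3SiCl, Et3N, hexane, rt
Reagents that add atoms: chlorotrimethylsilane, C[Si](C)(C)Cl
Why: Soft enolisation and O-silylation of a β-keto ester gives the β-silyloxy enoate; either alkene isomer serves in step 3.

Step 3
Reactants: 5 methyl (2E)-7-methyl-3-(trimethylsilyloxy)octa-2,6-dienoate
Product: 7 (1Z,3Z)-1-methoxy-7-methyl-1,3-bis(trimethylsilyloxy)octa-1,3,6-triene, via lithium dienolate 6 (not isolated)
Conditions: LiN(i-Pr)2, THF, −78 °C; Me3SiCl, −78 °C to rt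
Reagents that add atoms: chlorotrimethylsilane, C[Si](C)(C)Cl
Why: Kinetic γ-deprotonation of the vinylogous ester and O-silylation of the dienolate is the standard preparation of 1-methoxy-1,3-bis(silyloxy)-1,3-dienes; 4-alkyl members of this class form with the Z C3=C4 bond, and the diene is used crude after a non-aqueous work-up.

Step 4
Reactants: 8 methyl 3-(4-hydroxyphenyl)propanoate
Product: 9 methyl 3-[4-(tert-butyldimethylsilyloxy)phenyl]propanoate
Conditions: t-BuMe2SiCl, imidazole, DMF, rt
Reagents that add atoms: tert-butyldimethylsilyl chloride, CC(C)(C)[Si](C)(C)Cl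
Why: Imidazole-promoted silylation of a phenol; the aryl silyl ether survives organolithium, heat, dilute acid and quinone oxidation and is removed by fluoride at the end.

Step 5
Reactants: 9 methyl 3-[4-(tert-butyldimethylsilyloxy)phenyl]propanoate
Product: 11 3-[4-(tert-butyldimethylsilyloxy)phenyl]propanal, via diisobutylaluminium hemiacetal 10 (not isolated)
Conditions: i-Bu2AlH, CH2Cl2, −78 °C; MeOH, then aq. potassium sodium tartrate
Reagents that add atoms: none
Why: Partial reduction of a methyl ester with one equivalent of hydride at low temperature; the tetrahedral aluminium hemiacetal persists at −78 °C and releases the aldehyde only on hydrolysis.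

Step 6
Reactants: 11 3-[4-(tert-butyldimethylsilyloxy)phenyl]propanal
Product: 12 tert-butyl[4-(4,4-dibromobut-3-enyl)phenoxy]dimethylsilane
Conditions: CBr4, PPh3, CH2Cl2, 0 °C
Reagents that add atoms: carbon tetrabromide, BrC(Br)(Br)Br
Why: First stage of the Corey–Fuchs homologation, a Wittig-type olefination of the aldehyde by the dibromomethylene ylide formed in the flask.

Step 7
Reactants: 12 tert-butyl[4-(4,4-dibromobut-3-enyl)phenoxy]dimethylsilane
Product: 14 methyl 5-[4-(tert-butyldimethylsilyloxy)phenyl]pent-2-ynoate, via lithium acetylide 13 (not isolated)
Conditions: n-BuLi (2.1 equiv), THF, −78 to 0 °C; ClCO2Me, −78 °C to rt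
Reagents that add atoms: methyl chloroformate, COC(=O)Cl
Why: Second stage of the Corey–Fuchs sequence: bromine–lithium exchange and Fritsch–Buttenberg–Wiechell rearrangement give the lithium acetylide, which is acylated by the chloroformate; the aryl silyl ether is inert to n-BuLi at these temperatures.

Step 8
Reactants: 7 (1Z,3Z)-1-methoxy-7-methyl-1,3-bis(trimethylsilyloxy)octa-1,3,6-triene; 14 methyl 5-[4-(tert-butyldimethylsilyloxy)phenyl]pent-2-ynoate
Product: 16 methyl 2,4-dihydroxy-5-(3-methylbut-2-enyl)-6-{2-[4-(tert-butyldimethylsilyloxy)phenyl]ethyl}benzoate, via cyclohexa-1,4-diene cycloadduct 15 (not isolated)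
Conditions: 7 (2.5 equiv), toluene, sealed tube, 120 °C; then 1 M aq. HCl, THF, 0 °C
Reagents that add atoms: none
Why: A normal-demand Diels–Alder reaction: the three oxygen donors raise the HOMO of 7 and put its largest coefficient on C4, the prenyl-bearing terminus, while the ester puts the largest LUMO coefficient of 14 on the β-carbon, so the asynchronous but concerted [4+2] joins diene C4 to the alkyne β-carbon (C5–C6 of ring A) and diene C1 to the α-carbon (C1–C2). The closest known reaction type is the cycloaddition of 1,1-dioxygenated 3-silyloxybuta-1,3-dienes with acetylenic esters, which gives resorcylates after loss of alcohol. Ring A is closed as a six-membered carbocycle by this [4+2] cycloaddition, first as the cyclohexa-1,4-diene 15. On acidic work-up the silyl groups are hydrolysed, the mixed silyl methyl ketal at C2 collapses with loss of methanol, and enolisation with loss of the C5 hydrogen gives the arene, the hydrogen-bonded resorcylate being the thermodynamic sink. The two stereocentres of 15 (C2 and C5) form without control and both vanish on aromatisation, so no stereocentre has to be set. The selectivity needed is orientational and is secured by the matched polarisation of the partners; the opposite adduct would put the prenyl group next to the ester and is disfavoured electronically and sterically. The Z geometry of the C3=C4 bond of 7 holds the prenyl group outside the s-cis diene, which keeps the cisoid conformer accessible and denies the allylic CH2 a 1,5-hydrogen shift. The isolated trisubstituted alkene of the prenyl group and the aryl silyl ether are spectators under these conditions.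

Step 9
Reactants: 16 methyl 2,4-dihydroxy-5-(3-methylbut-2-enyl)-6-{2-[4-(tert-butyldimethylsilyloxy)phenyl]ethyl}benzoate
Product: 18 methyl 7-hydroxy-2,2-dimethyl-5-{2-[4-(tert-butyldimethylsilyloxy)phenyl]ethyl}-2H-chromene-6-carboxylate, via ortho-quinone methide 17 (not isolated)
Conditions: DDQ (1.1 equiv), toluene, 80 °C
Reagents that add atoms: none
Why: Dehydrogenative cyclisation of an ortho-prenylphenol: DDQ abstracts hydride from the benzylic and allylic CH2 next to the free C4 hydroxyl, and the resulting ortho-quinone methide closes ring B by oxa-6π electrocyclisation; the C5 chain has only the C4 oxygen as ortho neighbour, so no other pyran can form.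

Step 10
Reactants: 18 methyl 7-hydroxy-2,2-dimethyl-5-{2-[4-(tert-butyldimethylsilyloxy)phenyl]ethyl}-2H-chromene-6-carboxylate; 2 1-bromo-3-methylbut-2-ene (prenyl bromide)
Product: 20 methyl 7-hydroxy-2,2-dimethyl-8-(3-methylbut-2-enyl)-5-{2-[4-(tert-butyldimethylsilyloxy)phenyl]ethyl}-2H-chromene-6-carboxylate, via sodium phenoxide 19 (not isolated)
Conditions: NaH, toluene, 0 °C to rt; then 2, rt to 50 °C
Reagents that add atoms: none
Why: Ortho C-alkylation of a sodium phenoxide in a non-polar solvent, as used for C-prenylation of salicylate esters: the tight ion pair chelated between phenoxide oxygen and ester carbonyl shields oxygen, and C3 (chromene C8), flanked by both ring oxygens, is the only unsubstituted ring carbon; the dienone re-aromatises by proton transfer.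

Step 11
Reactants: 20 methyl 7-hydroxy-2,2-dimethyl-8-(3-methylbut-2-enyl)-5-{2-[4-(tert-butyldimethylsilyloxy)phenyl]ethyl}-2H-chromene-6-carboxylate
Product: 21 methyl 7-hydroxy-5-[2-(4-hydroxyphenyl)ethyl]-2,2-dimethyl-8-(3-methylbut-2-enyl)-2H-chromene-6-carboxylate
Conditions: Bu4NF, AcOH, THF, 0 °C
Reagents that add atoms: none
Why: Fluoride cleavage of an aryl silyl ether; the acetic acid buffer keeps the medium near neutral so that ester, chromene and ortho-prenylphenol are untouched.

## Compound list

1 | methyl acetoacetate | COC(=O)CC(C)=O | starting material
2 | 1-bromo-3-methylbut-2-ene (prenyl bromide) | CC(C)=CCBr | starting material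
3 | sodium lithium dianion of methyl acetoacetate | [Na+].[Li+].COC([O-])=CC(=C)[O-] | intermediate
4 | methyl 7-methyl-3-oxooct-6-enoate | COC(=O)CC(=O)CCC=C(C)C | intermediate
5 | methyl (2E)-7-methyl-3-(trimethylsilyloxy)octa-2,6-dienoate (E isomer drawn; the Z isomer may accompany it) | COC(=O)/C=C(/O[Si](C)(C)C)CCC=C(C)C | intermediate
6 | lithium dienolate of 5, (3Z)-1-methoxy-7-methyl-3-(trimethylsilyloxy)octa-1,3,6-trien-1-olate | [Li+].COC([O-])=C/C(O[Si](C)(C)C)=C/CC=C(C)C | intermediate
7 | (1Z,3Z)-1-methoxy-7-methyl-1,3-bis(trimethylsilyloxy)octa-1,3,6-triene | CO/C(O[Si](C)(C)C)=C/C(O[Si](C)(C)C)=C/CC=C(C)C | intermediate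
8 | methyl 3-(4-hydroxyphenyl)propanoate | COC(=O)CCc1ccc(O)cc1 | starting material
9 | methyl 3-[4-(tert-butyldimethylsilyloxy)phenyl]propanoate | COC(=O)CCc1ccc(O[Si](C)(C)C(C)(C)C)cc1 | intermediate
10 | diisobutylaluminium methyl hemiacetal of 11 (racemic) | COC(CCc1ccc(O[Si](C)(C)C(C)(C)C)cc1)O[Al](CC(C)C)CC(C)C | intermediate
11 | 3-[4-(tert-butyldimethylsilyloxy)phenyl]propanal | O=CCCc1ccc(O[Si](C)(C)C(C)(C)C)cc1 | intermediate
12 | tert-butyl[4-(4,4-dibromobut-3-enyl)phenoxy]dimethylsilane | BrC(Br)=CCCc1ccc(O[Si](C)(C)C(C)(C)C)cc1 | intermediate
13 | lithium 4-[4-(tert-butyldimethylsilyloxy)phenyl]but-1-yn-1-ide | [Li+].[C-]#CCCc1ccc(O[Si](C)(C)C(C)(C)C)cc1 | intermediate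
14 | methyl 5-[4-(tert-butyldimethylsilyloxy)phenyl]pent-2-ynoate | COC(=O)C#CCCc1ccc(O[Si](C)(C)C(C)(C)C)cc1 | intermediate
15 | methyl 2-{2-[4-(tert-butyldimethylsilyloxy)phenyl]ethyl}-6-methoxy-3-(3-methylbut-2-enyl)-4,6-bis(trimethylsilyloxy)cyclohexa-1,4-diene-1-carboxylate (racemic mixture of diastereomers, both centres lost on aromatisation) | COC(=O)C1=C(CCc2ccc(O[Si](C)(C)C(C)(C)C)cc2)C(CC=C(C)C)C(O[Si](C)(C)C)=CC1(OC)O[Si](C)(C)C | intermediate
16 | methyl 2,4-dihydroxy-5-(3-methylbut-2-enyl)-6-{2-[4-(tert-butyldimethylsilyloxy)phenyl]ethyl}benzoate | COC(=O)c1c(O)cc(O)c(CC=C(C)C)c1CCc1ccc(O[Si](C)(C)C(C)(C)C)cc1 | intermediate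
17 | ortho-quinone methide, methyl 6-hydroxy-3-[(Z)-3-methylbut-2-enylidene]-4-oxo-2-{2-[4-(tert-butyldimethylsilyloxy)phenyl]ethyl}cyclohexa-1,5-diene-1-carboxylate | COC(=O)C1=C(CCc2ccc(O[Si](C)(C)C(C)(C)C)cc2)/C(=C/C=C(C)C)C(=O)C=C1O | intermediate
18 | methyl 7-hydroxy-2,2-dimethyl-5-{2-[4-(tert-butyldimethylsilyloxy)phenyl]ethyl}-2H-chromene-6-carboxylate | COC(=O)c1c(O)cc2c(c1CCc1ccc(O[Si](C)(C)C(C)(C)C)cc1)C=CC(C)(C)O2 | intermediate
19 | sodium phenoxide of 18 | [Na+].COC(=O)c1c([O-])cc2c(c1CCc1ccc(O[Si](C)(C)C(C)(C)C)cc1)C=CC(C)(C)O2 | intermediate
20 | methyl 7-hydroxy-2,2-dimethyl-8-(3-methylbut-2-enyl)-5-{2-[4-(tert-butyldimethylsilyloxy)phenyl]ethyl}-2H-chromene-6-carboxylate | COC(=O)c1c(O)c(CC=C(C)C)c2c(c1CCc1ccc(O[Si](C)(C)C(C)(C)C)cc1)C=CC(C)(C)O2 | intermediate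
21 | methyl 7-hydroxy-5-[2-(4-hydroxyphenyl)ethyl]-2,2-dimethyl-8-(3-methylbut-2-enyl)-2H-chromene-6-carboxylate | COC(=O)c1c(O)c(CC=C(C)C)c2c(c1CCc1ccc(O)cc1)C=CC(C)(C)O2 | target

## Step count and risks

Total: 11 steps. Longest linear sequence: 8 steps (steps 4–11, from 8); the diene branch (steps 1–3) joins in step 8.

**Step 8 (key step).** The cycloaddition of a 4-substituted diene with an alkyl-substituted, singly activated alkyne is likely to be slow. Thermal decay of the diene (silyl migration, isomerisation that turns the prenyl group inward, adventitious hydrolysis) may then outrun ring formation, or an open-chain conjugate adduct may form without ring closure. The fallback replaces the alkyne by the isomeric allene, a much stronger dienophile, and sets out from aldehyde 11. Oxidation with NaClO2 and NaH2PO4 in the presence of 2-methylbut-2-ene should give 3-[4-(tert-butyldimethylsilyloxy)phenyl]propanoic acid F1. Oxalyl chloride with catalytic DMF converts it into 3-[4-(tert-butyldimethylsilyloxy)phenyl]propanoyl chloride F2. Et3N and methyl (triphenylphosphoranylidene)acetate (Wittig reaction of the ketene formed in the flask) then give methyl 5-[4-(tert-butyldimethylsilyloxy)phenyl]penta-2,3-dienoate F3. Cycloaddition of 7 across the 2,3-double bond of the allenoate, at or slightly above room temperature and with the same orientation, would give the alkylidenecyclohexene cycloadduct F4 (not isolated). On the same acidic work-up F4 loses methanol and its silyl groups and moves the exocyclic double bond into the ring, returning to the route at 16.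

**Step 10.** O-alkylation of the phenoxide may compete with C-alkylation. A second alkylation with dearomatisation and silyl transfer from the ring C ether to the phenoxide are further possibilities. The fallback goes through oxygen on purpose and sets out from 18. Allylic substitution catalysed by zerovalent palladium, with tert-butyl 2-methylbut-3-en-2-yl carbonate and Pd(PPh3)4 in THF, should give the tertiary allyl ether methyl 2,2-dimethyl-7-[(2-methylbut-3-en-2-yl)oxy]-5-{2-[4-(tert-butyldimethylsilyloxy)phenyl]ethyl}-2H-chromene-6-carboxylate F5. Heating in toluene or N,N-diethylaniline brings about the aromatic Claisen rearrangement, which inverts the allyl unit and delivers the linear prenyl group to the only free ortho carbon, rejoining the route at 20.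

**Step 9.** The quinone may oxidise the electron-rich resorcinol ring or abstract hydride from the bibenzyl CH2 para to the silyloxy group, and conversion may stall through charge-transfer complexation. The fallback is a non-oxidative closure from 16. PhSeCl in CH2Cl2 at −78 °C should effect 6-endo selenoetherification (oxygen attack on the tertiary carbon) to give methyl 7-hydroxy-2,2-dimethyl-3-(phenylselanyl)-5-{2-[4-(tert-butyldimethylsilyloxy)phenyl]ethyl}chromane-6-carboxylate F6. Oxidation with H2O2 and syn-elimination of the selenoxide, which has β-hydrogens only at the benzylic carbon, leads back to 18.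

**Step 5.** The aluminium hemiacetal may collapse before the quench and be reduced further, giving mixtures of alcohol, aldehyde and ester. The fallback from 9 is full reduction with LiAlH4 to 3-[4-(tert-butyldimethylsilyloxy)phenyl]propan-1-ol F7, followed by oxidation with Dess–Martin periodinane, which returns to 11.

## Further compounds

F1 | step 8 | 3-[4-(tert-butyldimethylsilyloxy)phenyl]propanoic acid | OC(=O)CCc1ccc(O[Si](C)(C)C(C)(C)C)cc1
F2 | step 8 | 3-[4-(tert-butyldimethylsilyloxy)phenyl]propanoyl chloride | ClC(=O)CCc1ccc(O[Si](C)(C)C(C)(C)C)cc1
F3 | step 8 | methyl 5-[4-(tert-butyldimethylsilyloxy)phenyl]penta-2,3-dienoate (racemic) | COC(=O)C=C=CCc1ccc(O[Si](C)(C)C(C)(C)C)cc1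
F4 | step 8 | methyl 2-{2-[4-(tert-butyldimethylsilyloxy)phenyl]ethylidene}-6-methoxy-3-(3-methylbut-2-enyl)-4,6-bis(trimethylsilyloxy)cyclohex-4-ene-1-carboxylate (stereoisomer mixture) | COC(=O)C1C(=CCc2ccc(O[Si](C)(C)C(C)(C)C)cc2)C(CC=C(C)C)C(O[Si](C)(C)C)=CC1(OC)O[Si](C)(C)C
F5 | step 10 | methyl 2,2-dimethyl-7-[(2-methylbut-3-en-2-yl)oxy]-5-{2-[4-(tert-butyldimethylsilyloxy)phenyl]ethyl}-2H-chromene-6-carboxylate | COC(=O)c1c(OC(C)(C)C=C)cc2c(c1CCc1ccc(O[Si](C)(C)C(C)(C)C)cc1)C=CC(C)(C)O2
F6 | step 9 | methyl 7-hydroxy-2,2-dimethyl-3-(phenylselanyl)-5-{2-[4-(tert-butyldimethylsilyloxy)phenyl]ethyl}chromane-6-carboxylate (racemic) | COC(=O)c1c(O)cc2c(c1CCc1ccc(O[Si](C)(C)C(C)(C)C)cc1)CC([Se]c1ccccc1)C(C)(C)O2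
F7 | step 5 | 3-[4-(tert-butyldimethylsilyloxy)phenyl]propan-1-ol | OCCCc1ccc(O[Si](C)(C)C(C)(C)C)cc1
A1 | alternative 1 | (3E)-1-[4-(methoxymethoxy)phenyl]-9-methyldeca-3,8-dien-5-one | COCOc1ccc(CC/C=C/C(=O)CCC=C(C)C)cc1
A2 | alternative 1 | methyl trans-2-hydroxy-6-{2-[4-(methoxymethoxy)phenyl]ethyl}-3-(3-methylbut-2-enyl)-4-oxocyclohex-2-ene-1-carboxylate (racemic, one enantiomer drawn) | COC(=O)[C@@H]1[C@@H](CCc2ccc(OCOC)cc2)CC(=O)C(CC=C(C)C)=C1O
A3 | alternative 2 | 3-{2-[4-(2,2-dimethylpropanoyloxy)phenyl]ethyl}cyclobut-2-en-1-one | CC(C)(C)C(=O)Oc1ccc(CCC2=CC(=O)C2)cc1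
A4 | alternative 2 | triisopropyl[(5-methylhex-4-en-1-yn-1-yl)oxy]silane | CC(C)=CCC#CO[Si](C(C)C)(C(C)C)C(C)C
A5 | alternative 2 | 4-{2-[3-hydroxy-4-(3-methylbut-2-enyl)-5-(triisopropylsilyloxy)phenyl]ethyl}phenyl 2,2-dimethylpropanoate | CC(C)=CCc1c(O)cc(CCc2ccc(OC(=O)C(C)(C)C)cc2)cc1O[Si](C(C)C)(C(C)C)C(C)C
A6 | alternative 3 | methyl 5-formyl-2,4-dihydroxy-6-{2-[4-(methoxymethoxy)phenyl]ethyl}-3-(3-methylbut-2-enyl)benzoate | COC(=O)c1c(O)c(CC=C(C)C)c(O)c(C=O)c1CCc1ccc(OCOC)cc1
A7 | alternative 3 | methyl 7-hydroxy-5-{2-[4-(methoxymethoxy)phenyl]ethyl}-2,2-dimethyl-8-(3-methylbut-2-enyl)-2H-chromene-6-carboxylate | COC(=O)c1c(O)c(CC=C(C)C)c2c(c1CCc1ccc(OCOC)cc1)C=CC(C)(C)O2
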